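**Plan**
- Retrosynthetic cuts: butenolide ⇒ 2-silylfuran (oxidation level only); C6–OAc and C8–H ⇒ C6 ketone with C7=C8; ring A cut at C10–C1 and C5–C4 (retro-[4+2]) ⇒ prochiral quinol ether 13 + 4-methyl-1,3-pentadiene; C9–C11 ⇒ quinone monoketal + furylethyllithium.
- Enabling feature: ring B (C5–C10) carries oxygen at C6 and C9 across the ring and methyls at C8 and C10, so it is a reduced 3,5-dimethyl-p-quinol whose two enone halves (C5=C10, C7=C8) are enantiotopic. Ring A (C10, C1–C5) has its gem-dimethyl carbon C4 next to C5, the pattern of a 4-methyl-1,3-pentadiene cycloadduct.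
- Forward order: the furan ring is bought (3-bromofuran), ring B comes from a phenol, ring A is closed last by a catalytic desymmetrising Diels–Alder reaction. The helpers are the O–SiMe3 group (catalyst compatibility, removed in step 8) and the furyl SiEt3 group (directs the final oxidation to C16, lost in step 12).
- Stereochemistry: C10, C9 and C5 (first cis) arise in the cycloaddition (face: syn to the C9 oxygen; choice of enone half: chiral oxazaborolidinium). C5 is turned trans by enolate equilibration, C8 comes from axial protonation in Li/NH3, C6 from α-face hydride delivery.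

Key step: step 6

Remark: labdane numbering is used for all decalin compounds (C1–C10 ring carbons, C11–C16 side chain, C17 on C8, C20 on C10); β is the face of the C10 methyl, α the face of the C9 oxygen.
Assumption: the catalyst antipode written in step 6 (from (R)-α,α-diphenylprolinol) is the one taken from the α-C–H···O binding model to lead to the (5R,9R,10S) adduct; if the model points the other way, the (S)-catalyst is used and nothing else changes.

**Step 1**
Reactants: 1 3-bromofuran
Product: 3 3-bromo-2-(triethylsilyl)furan, via 3-bromo-2-lithiofuran 2 (not isolated)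
Conditions: LDA, THF, −78 °C; then Et3SiCl, −78 → 0 °C
Reagents that add atoms: chlorotriethylsilane, CC[Si](Cl)(CC)CC
Why: LDA removes the most acidic proton of 3-bromofuran (C2–H, between O and Br) and the 2-lithiofuran is silylated (directed metalation and electrophilic quench), which places silicon on the furan carbon that later becomes the lactone carbonyl.

**Step 2**
Reactants: 3 3-bromo-2-(triethylsilyl)furan; 4 oxirane
Product: 6 2-[2-(triethylsilyl)furan-3-yl]ethan-1-ol, via 3-lithio-2-(triethylsilyl)furan 5 (not isolated)
Conditions: n-BuLi, Et2O, −78 °C; then oxirane, BF3·OEt2, −78 °C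
Reagents that add atoms: none
Why: bromine–lithium exchange gives the 3-furyllithium, which opens BF3-activated oxirane at −78 °C (Lewis-acid-assisted epoxide opening by an aryllithium), below the temperature at which 3-lithiofurans isomerise.

**Step 3**
Reactants: 6 2-[2-(triethylsilyl)furan-3-yl]ethan-1-ol
Product: 7 3-(2-iodoethyl)-2-(triethylsilyl)furan
Conditions: I2, PPh3, imidazole, CH2Cl2, 0 °C → rt
Reagents that add atoms: iodine, II
Why: Appel-type iodination of a primary alcohol, which proceeds under neutral conditions that leave the furylsilane intact.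

**Step 4**
Reactants: 8 4-methoxy-2,6-dimethylphenol
Product: 9 4,4-dimethoxy-2,6-dimethylcyclohexa-2,5-dien-1-one
Conditions: PhI(OAc)2, MeOH, 0 °C → rt
Reagents that add atoms: methanol, CO
Why: hypervalent-iodine oxidative dearomatisation of a p-methoxyphenol in methanol gives the quinone monoketal, in which only the carbonyl flanked by the two methyl-bearing carbons is free.

**Step 5**
Reactants: 7 3-(2-iodoethyl)-2-(triethylsilyl)furan; 9 4,4-dimethoxy-2,6-dimethylcyclohexa-2,5-dien-1-one
Product: 13 3,5-dimethyl-4-{2-[2-(triethylsilyl)furan-3-yl]ethyl}-4-[(trimethylsilyl)oxy]cyclohexa-2,5-dien-1-one, via alkyllithium 10 (not isolated), via lithium alkoxide 11 (not isolated), via silyl ether ketal 12 (not isolated)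
Conditions: 7, t-BuLi (2 equiv), Et2O–pentane, −78 °C; then 9, −78 °C; then Me3SiCl, −78 → 0 °C; then SiO2, 10% aq. oxalic acid, CH2Cl2, rt
Reagents that add atoms: chlorotrimethylsilane, C[Si](C)(C)Cl; water, O
Why: iodine–lithium exchange gives the primary alkyllithium, which adds 1,2 to the only free carbonyl of the monoketal; the tertiary alkoxide is capped as its TMS ether and the doubly allylic dimethyl ketal is then hydrolysed by mild acid that the hindered tertiary silyl ether should survive (quinone-monoketal route to p-quinols).

**Step 6**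
Reactants: 13 3,5-dimethyl-4-{2-[2-(triethylsilyl)furan-3-yl]ethyl}-4-[(trimethylsilyl)oxy]cyclohexa-2,5-dien-1-one; 14 4-methyl-1,3-pentadiene
Product: 15 (5R,9R,10S)-16-(triethylsilyl)-9-[(trimethylsilyl)oxy]-15,16-epoxylabda-2,7,13(16),14-tetraen-6-one
Conditions: B-o-tolyl oxazaborolidine from (R)-α,α-diphenylprolinol·AlBr3 (20 mol%), 14 (5 equiv), CH2Cl2, −78 → −40 °C
Reagents that add atoms: none
Why: Proposed new method: the cationic oxazaborolidinium binds the unhindered C6 carbonyl of 13 on the lone pair syn to one vinylic α-C–H (B–O coordination plus C–H···O contact), so that one of the two enantiotopic β-methyl enone units lies in the chiral pocket with its LUMO lowered and reacts with 14 in a concerted but strongly asynchronous [4+2] cycloaddition, the C10–C1 bond (CH2 terminus to β-carbon) leading and the gem-dimethylallyl terminus carrying the developing positive charge, which should ease the strain that the Z-methyl of the diene normally causes. The closest known reaction types are the oxazaborolidinium-catalysed enantioselective Diels–Alder reactions of quinones, quinone monoketals and cyclic enones and the Lewis-acid-promoted "ortho"-selective cycloadditions of 4-methyl-1,3-pentadiene to enones; what has not been shown is catalyst control over the two enantiotopic enone units of a quinol ether. Ring A (C10–C1–C2–C3–C4–C5) is closed by intermolecular [4+2] cycloaddition, both new σ-bonds being formed suprafacially on the same face of ring B. C10 (quaternary) and C5 therefore come out cis, C9 becomes stereogenic through the desymmetrisation and is fixed relative to C10 by attack on the ring face syn to the silyloxy group and anti to the carbon chain (the known facial preference of 4-alkyl-4-oxy-cyclohexadienones), and the absolute configuration is fixed by the catalyst, which leaves open the oxygen-bearing face of the C5=C10 unit, whereas the mirror-related complex could only offer the chain-bearing face of the C7=C8 unit (mismatched). The step needs site, face, regio- and chemoselectivity: site and face are secured by this matched pairing of catalyst shielding and substrate bias, regiochemistry by the single carbonyl (nucleophilic CH2 terminus to C10, CMe2 terminus to C5), no endo/exo issue arises because neither diene terminus is stereogenic, and the furan is kept from competing as a nucleophile by its bulky 2-silyl group and the low temperature.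

**Step 7**
Reactants: 15 (5R,9R,10S)-16-(triethylsilyl)-9-[(trimethylsilyl)oxy]-15,16-epoxylabda-2,7,13(16),14-tetraen-6-one
Product: 16 (5R,9R,10S)-16-(triethylsilyl)-9-[(trimethylsilyl)oxy]-15,16-epoxylabda-7,13(16),14-trien-6-one
Conditions: H2 (3 atm), RhCl(PPh3)3 (10 mol%), PhH–EtOH, rt
Reagents that add atoms: none
Why: homogeneous hydrogenation with Wilkinson's catalyst should reduce the cis-disubstituted C2=C3 alkene and leave the trisubstituted conjugated C7=C8 enone, the furan and both silyl groups untouched.

**Step 8**
Reactants: 16 (5R,9R,10S)-16-(triethylsilyl)-9-[(trimethylsilyl)oxy]-15,16-epoxylabda-7,13(16),14-trien-6-one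
Product: 18 (5S,9R,10S)-9-hydroxy-16-(triethylsilyl)-15,16-epoxylabda-7,13(16),14-trien-6-one, via cis-fused hydroxy enone 17 (not isolated)
Conditions: K2CO3, MeOH, rt → 40 °C
Reagents that add atoms: none
Why: methanolysis removes the O-silyl group and the base equilibrates C5 through the cross-conjugated dienolate of the C6 ketone to the trans-fused decalin (5α-H, both ring-fusion bonds equatorial), which is also the product of protonation anti to the C10 methyl.

**Step 9**
Reactants: 18 (5S,9R,10S)-9-hydroxy-16-(triethylsilyl)-15,16-epoxylabda-7,13(16),14-trien-6-one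
Product: 19 (5S,8R,9R,10S)-9-hydroxy-16-(triethylsilyl)-15,16-epoxylabda-13(16),14-dien-6-one
Conditions: Li, NH3(l)–THF, −78 °C; then isoprene, NH4Cl
Reagents that add atoms: none
Why: in this dissolving-metal enone reduction the β-carbon C8 is protonated axially from the β-face, which gives the equatorial 8α-methyl group (the epimer free of a syn-diaxial contact with the C10 methyl), while the C9 oxygen, present as its lithium alkoxide, is too poor a leaving group to be expelled.

**Step 10**
Reactants: 19 (5S,8R,9R,10S)-9-hydroxy-16-(triethylsilyl)-15,16-epoxylabda-13(16),14-dien-6-one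
Product: 20 (5S,6R,8R,9R,10S)-16-(triethylsilyl)-15,16-epoxylabda-13(16),14-diene-6β,9α-diol
Conditions: NaBH4, MeOH, 0 °C
Reagents that add atoms: none
Why: hydride should attack the C6 ketone from the α-face because the β-face is closed by the axial C10 methyl and the axial C4 methyl, giving the axial 6β-alcohol.

**Step 11**
Reactants: 20 (5S,6R,8R,9R,10S)-16-(triethylsilyl)-15,16-epoxylabda-13(16),14-diene-6β,9α-diol
Product: 21 (5S,6R,8R,9R,10S)-6β-acetoxy-16-(triethylsilyl)-15,16-epoxylabda-13(16),14-dien-9α-ol
Conditions: Ac2O, DMAP, Et3N, CH2Cl2, rt → 40 °C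
Reagents that add atoms: acetic anhydride, CC(=O)OC(C)=O
Why: DMAP-catalysed acylation esterifies the secondary 6β-hydroxyl and leaves the tertiary 9α-hydroxyl, flanked by a quaternary carbon, free.

**Step 12**
Reactants: 21 (5S,6R,8R,9R,10S)-6β-acetoxy-16-(triethylsilyl)-15,16-epoxylabda-13(16),14-dien-9α-ol
Product: 22 (5S,6R,8R,9R,10S)-6β-acetoxy-9α-hydroxylabd-13-en-16,15-olide
Conditions: AcOOH (ca. 35% in AcOH), NaOAc, CH2Cl2, 0 °C → rt
Reagents that add atoms: peracetic acid, CC(=O)OO
Why: the peracid attacks the silyl-bearing furan carbon (ipso attack favoured by the β-silicon effect), a carbon-to-oxygen silyl shift gives the 2-silyloxyfuran, and its hydrolysis gives the conjugated butenolide with the carbonyl at the former C–Si carbon (peracid oxidation of 2-silylfurans to butenolides), so the 16,15-olide and not its 15,16-isomer is formed.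

**Compound list**
1 | 3-bromofuran | Brc1ccoc1 | starting material
2 | 3-bromo-2-lithiofuran | [Li]c1occc1Br | intermediate
3 | 3-bromo-2-(triethylsilyl)furan | CC[Si](CC)(CC)c1occc1Br | intermediate
4 | oxirane | C1CO1 | starting material
5 | 3-lithio-2-(triethylsilyl)furan | [Li]c1ccoc1[Si](CC)(CC)CC | intermediate
6 | 2-[2-(triethylsilyl)furan-3-yl]ethan-1-ol | OCCc1ccoc1[Si](CC)(CC)CC | intermediate
7 | 3-(2-iodoethyl)-2-(triethylsilyl)furan | ICCc1ccoc1[Si](CC)(CC)CC | intermediate
8 | 4-methoxy-2,6-dimethylphenol | COc1cc(C)c(O)c(C)c1 | starting material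
9 | 4,4-dimethoxy-2,6-dimethylcyclohexa-2,5-dien-1-one | COC1(OC)C=C(C)C(=O)C(C)=C1 | intermediate
10 | 2-[2-(triethylsilyl)furan-3-yl]ethyllithium | [Li]CCc1ccoc1[Si](CC)(CC)CC | intermediate
11 | lithium 4,4-dimethoxy-2,6-dimethyl-1-{2-[2-(triethylsilyl)furan-3-yl]ethyl}cyclohexa-2,5-dien-1-olate | [Li]OC1(CCc2ccoc2[Si](CC)(CC)CC)C(C)=CC(OC)(OC)C=C1C | intermediate
12 | 3-{2-[4,4-dimethoxy-2,6-dimethyl-1-[(trimethylsilyl)oxy]cyclohexa-2,5-dien-1-yl]ethyl}-2-(triethylsilyl)furan | COC1(OC)C=C(C)C(O[Si](C)(C)C)(CCc2ccoc2[Si](CC)(CC)CC)C(C)=C1 | intermediate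
13 | 3,5-dimethyl-4-{2-[2-(triethylsilyl)furan-3-yl]ethyl}-4-[(trimethylsilyl)oxy]cyclohexa-2,5-dien-1-one (achiral quinol ether) | O=C1C=C(C)C(O[Si](C)(C)C)(CCc2ccoc2[Si](CC)(CC)CC)C(C)=C1 | intermediate
14 | 4-methyl-1,3-pentadiene | CC(C)=CC=C | starting material
15 | (5R,9R,10S)-16-(triethylsilyl)-9-[(trimethylsilyl)oxy]-15,16-epoxylabda-2,7,13(16),14-tetraen-6-one; cis-fused, 5β-H, 10β-CH3, 9α-OSiMe3 | O=C1C=C(C)[C@](O[Si](C)(C)C)(CCc2ccoc2[Si](CC)(CC)CC)[C@@]2(C)CC=CC(C)(C)[C@@H]12 | intermediate
16 | (5R,9R,10S)-16-(triethylsilyl)-9-[(trimethylsilyl)oxy]-15,16-epoxylabda-7,13(16),14-trien-6-one; cis-fused | O=C1C=C(C)[C@](O[Si](C)(C)C)(CCc2ccoc2[Si](CC)(CC)CC)[C@@]2(C)CCCC(C)(C)[C@@H]12 | intermediate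
17 | (5R,9R,10S)-9-hydroxy-16-(triethylsilyl)-15,16-epoxylabda-7,13(16),14-trien-6-one; cis-fused, 5β-H | O=C1C=C(C)[C@](O)(CCc2ccoc2[Si](CC)(CC)CC)[C@@]2(C)CCCC(C)(C)[C@@H]12 | intermediate
18 | (5S,9R,10S)-9-hydroxy-16-(triethylsilyl)-15,16-epoxylabda-7,13(16),14-trien-6-one; trans-fused, 5α-H | O=C1C=C(C)[C@](O)(CCc2ccoc2[Si](CC)(CC)CC)[C@@]2(C)CCCC(C)(C)[C@H]12 | intermediate
19 | (5S,8R,9R,10S)-9-hydroxy-16-(triethylsilyl)-15,16-epoxylabda-13(16),14-dien-6-one; 8α-CH3 | O=C1C[C@@H](C)[C@](O)(CCc2ccoc2[Si](CC)(CC)CC)[C@@]2(C)CCCC(C)(C)[C@H]12 | intermediate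
20 | (5S,6R,8R,9R,10S)-16-(triethylsilyl)-15,16-epoxylabda-13(16),14-diene-6β,9α-diol | O[C@@H]1C[C@@H](C)[C@](O)(CCc2ccoc2[Si](CC)(CC)CC)[C@@]2(C)CCCC(C)(C)[C@H]12 | intermediate
21 | (5S,6R,8R,9R,10S)-6β-acetoxy-16-(triethylsilyl)-15,16-epoxylabda-13(16),14-dien-9α-ol | CC(=O)O[C@@H]1C[C@@H](C)[C@](O)(CCc2ccoc2[Si](CC)(CC)CC)[C@@]2(C)CCCC(C)(C)[C@H]12 | intermediate
22 | (5S,6R,8R,9R,10S)-6β-acetoxy-9α-hydroxylabd-13-en-16,15-olide (CNP0205088.1) | CC(=O)O[C@@H]1C[C@@H](C)[C@](O)(CCC2=CCOC2=O)[C@@]2(C)CCCC(C)(C)[C@H]12 | target

**Totals**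
Total step count: 12. Longest linear sequence: 11 steps (1, 2, 3, 5–12, from 3-bromofuran).

**Steps most likely to fail**

Step 6 (Proposed new method). What may go wrong: the β-methyl enone next to a fully substituted carbon may be too weak a dienophile at the temperatures where the catalyst is selective, the acid catalyst may oligomerise the diene, or the furan may attack the activated dienone in a Friedel–Crafts sense. The diene may also leak to the enone unit outside the chiral pocket or to the chain-bearing face, which would erode enantiomeric and diastereomeric purity.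
Fallback (known chemistry), setting out from diene 14 and alkyllithium 10 and coming back to the route at 17: purchased 2,6-dimethyl-1,4-benzoquinone F1 and 14 are combined under oxazaborolidinium catalysis, for which quinones are established dienophiles. The catalyst binds the carbonyl flanked by two vinylic CH groups, the doubly activated methyl-bearing double bond reacts, and the CH2 terminus of the diene goes to the methyl-bearing carbon, which should give the cis-fused enedione F2. 1,2-Reduction (NaBH4, CeCl3, MeOH, −78 °C) of the less hindered C6 carbonyl should give the cis-fused 6-hydroxy-7-en-9-one F3 (the C6 configuration is of no consequence). Alkyllithium 10 (prepared as in step 5, one extra equivalent for the hydroxyl) is then added to the remaining C9 ketone from the convex β-face of the cis-fused bicycle to give the 6,9-diol F4 with the 9α-hydroxyl. MnO2 re-oxidises the allylic C6 alcohol to the cis-fused hydroxy enone F5, and hydrogenation as in step 7 gives 17, which enters the epimerisation of step 8.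

Step 9. What may go wrong: electron transfer may not stop at the enone (reduction of the silylfuran, or loss of the C9 oxygen by β-elimination from the radical anion), or C8 may be protonated equatorially.
Fallback, setting out from 18 and coming back at 20: 1,2-reduction of the enone (NaBH4, CeCl3, MeOH, −78 °C; hydride from the α-face) should give the allylic 6β-alcohol F6. A hydrogen-atom-transfer hydrogenation of the C7=C8 alkene (Mn(dpm)3, PhSiH3, t-BuOOH, i-PrOH) then passes through the tertiary C8 radical, which is expected to be quenched to the thermodynamically preferred equatorial 8α-methyl epimer, giving 20 without any electron-transfer reagent.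

Step 8. What may go wrong: the cis→trans equilibration at C5 may be slow or may not lie far enough on the trans side, since the equatorial C4 methyl sits close to the C6 carbonyl in the trans isomer.
Fallback, setting out from 16 and coming back at 18: 16 is converted with KHMDS (THF, −78 °C) into its cross-conjugated dienolate, which is protonated under kinetic control on the α-face, anti to the C10 methyl, by 2,6-di-tert-butylphenol to give the trans-fused silyl ether F7. Desilylation with citric acid in methanol at 0 °C, conditions that do not equilibrate C5, then gives 18.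

**Further compounds**
F1 | step 6 | 2,6-dimethyl-1,4-benzoquinone (purchased) | CC1=CC(=O)C=C(C)C1=O
F2 | step 6 | (4aR,8aS)-2,5,5,8a-tetramethyl-4a,5,8,8a-tetrahydronaphthalene-1,4-dione (cis-fused enedione; labdane-type C6 and C9 ketones, C7=C8, C2=C3) | O=C1C=C(C)C(=O)[C@@]2(C)CC=CC(C)(C)[C@@H]12
F3 | step 6 | cis-fused 6α-hydroxy-2,7-dien-9-one of F2 (labdane-type numbering) | O[C@H]1C=C(C)C(=O)[C@@]2(C)CC=CC(C)(C)[C@@H]12
F4 | step 6 | (5R,6S,9R,10S)-16-(triethylsilyl)-15,16-epoxylabda-2,7,13(16),14-tetraene-6α,9α-diol (cis-fused) | O[C@H]1C=C(C)[C@](O)(CCc2ccoc2[Si](CC)(CC)CC)[C@@]2(C)CC=CC(C)(C)[C@@H]12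
F5 | step 6 | (5R,9R,10S)-9-hydroxy-16-(triethylsilyl)-15,16-epoxylabda-2,7,13(16),14-tetraen-6-one (cis-fused) | O=C1C=C(C)[C@](O)(CCc2ccoc2[Si](CC)(CC)CC)[C@@]2(C)CC=CC(C)(C)[C@@H]12
F6 | step 9 | (5S,6R,9R,10S)-16-(triethylsilyl)-15,16-epoxylabda-7,13(16),14-triene-6β,9α-diol | O[C@@H]1C=C(C)[C@](O)(CCc2ccoc2[Si](CC)(CC)CC)[C@@]2(C)CCCC(C)(C)[C@H]12
F7 | step 8 | (5S,9R,10S)-16-(triethylsilyl)-9-[(trimethylsilyl)oxy]-15,16-epoxylabda-7,13(16),14-trien-6-one (trans-fused) | O=C1C=C(C)[C@](O[Si](C)(C)C)(CCc2ccoc2[Si](CC)(CC)CC)[C@@]2(C)CCCC(C)(C)[C@H]12
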